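(The data come from a simulation from invented constants; scatter was added.)

Constants I had none, so I read one off the two earlier runs, by way of three questions.

| flask | electrophile | nucleophile | free base | protic impurity | remark | time |
|---|---|---|---|---|---|---|
| delta | 1 M | 1.2 equiv | 0.66 equiv | 0.020 M | run made earlier |  |
| gamma | 1 M | 1.2 equiv | 1.4 equiv | 0.020 M | run made earlier |  |
| west | 1.0 M | 1.20 equiv | 0.500 equiv | 0.0200 M |  | 6.0 min |
| north-west | 1.0 M | 1.20 equiv | 0.750 equiv | 0.0200 M |  | 6.0 min |
| south-east | 1.0 M | 1.20 equiv | 1.10 equiv | 0.0200 M |  | 6.0 min |

| run | time / min | electrophile / % | product / % |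
|---|---|---|---|
| delta | 0.333 | 95.1 | 2.3 |
| delta | 0.667 | 90.5 | 4.6 |
| delta | 1.33 | 83.4 | 7.9 |
| delta | 2.00 | 75.9 | 13.1 |
| delta | 4.00 | 59.4 | 21.0 |
| gamma | 0.833 | 88.5 | 5.6 |
| gamma | 1.50 | 80.8 | 9.4 |
| gamma | 2.50 | 71.2 | 14.4 |
| gamma | 3.00 | 66.3 | 17.3 |
| gamma | 4.00 | 59.0 | 21.3 |

(standard deviation of a reading: 0.5 percentage points)

- a reading or a percentage of product counts all its forms, free or not
- what has gone from electrophile into another species counts as reacted, even if it can come back
- a reading of electrophile is of its free form alone

1. part of the electrophile that has reacted at the end, west
2. part of the electrophile that has reacted at the end, north-west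
3. part of the electrophile that has reacted at the end, south-east
4. what raising the equivalents of free base from its lowest to its highest value here does to the part of the electrophile that has reacted (changes below 5 percentage points count as none) (no change / it falls / it rises)

Does free base enter the rate? Gamma held 2.12 times delta's base, yet at 4.00 min electrophile stood at 59.4 % in delta and 59.0 % in gamma, a gap of 0.4 percentage points against a scatter of 0.5 points. So I pooled the two runs: 40.8 % of the electrophile lost, 21.2 % product.

What does a product cost? The electrophile lost was about twice the product, so I counted two electrophile and one nucleophile per product.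

How fast does it go? Let x be the fraction of electrophile lost, a the fraction left, r the equivalents of nucleophile, and b = 1 − x/(2r) the fraction of nucleophile left. At 4.00 min, a = 59.2 % and b = 83.0 %, so the electrophile stood lower, and on that count of two per nucleophile it was the limiting reagent. For a rate proportional to both, at fixed equivalents, log10(b/a) climbs in a straight line with charge times time. I called its slope g, the log clock 0.0367 M⁻¹ min⁻¹. Gamma's reading at 2.50 min gave 0.0368 M⁻¹ min⁻¹.

At 6.0 min and 1.0 M, log10(b/a) = 0.220, so b/a = 1.66, and solving for x gave 53.1 %. West, with the lowest base, held 0.500 M, more than the 0.285 M that one base per product and per impurity would take. So I reckoned 53.1 % for west, north-west and south-east alike, with no change.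

The forecast gave 49.5 %, 51 % and 51 %, and no change, holding that “the rate does not depend on base while base remains”.

West, north-west and south-east gave 51.9 %, 52.3 % and 52.5 %, and no change: from the lowest base to the highest the part reacted moved 0.57 points, under the 5 points that counts.

    electrophile + nucleophile → acid set free + product (k = 0.0627 M⁻¹ min⁻¹)
    nucleophile + acid set free ⇌ protonated nucleophile, settled at all times (K = 851 M⁻¹)
    acid set free + free base ⇌ salt of the base, settled at all times (K = 10000 M⁻¹)
    protic impurity + free base → quenched reagent (k = 4.40 M⁻¹ min⁻¹)
    electrophile + product ⇌ idle adduct, settled at all times (K = 29.0 M⁻¹)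

A neighbour of north-west kept its equivalents and its 6.0 min but charged 1.7 M of electrophile. The same log clock gave log10(b/a) = 0.374, so b/a = 2.37, x = 70.1 % and product 35.0 %. That flask had reacted 68.9 % of its electrophile and held 35.5 % product, all forms counted.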